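- 3 questions stand on this flask: what has stopped it, if anything, and how much target and isomer of the product it then holds. Sunday's run is this same flask, followed for a short time.

| flask | starting material | protic impurity | remark | time |
|---|---|---|---|---|
| Sunday's | 1 M (fed, over 1.2 s) | 0.30 M | the very flask that is asked about, followed so far; the fed solution adds 1.0 times the starting volume |  |
| Tuesday's | 2 M (fed, over 1.2 s) | 0.30 M | run made earlier; the fed solution adds 1.0 times the starting volume |  |
| flask | 1.0 M (fed, over 1.2 s) | 0.300 M | the fed solution adds 1.0 times the starting volume | 6.0 min |

Sunday's run (percent of the starting material charged)

| time / s | target / % | isomer of the product / % |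
|---|---|---|
| 10.0 | 16.5 | 26.0 |
| 25.0 | 14.6 | 28.1 |
| 50.0 | 14.0 | 29.5 |
| 80.0 | 13.9 | 30.5 |

Tuesday's run (percent of the starting material charged)

| time / min | target / % | isomer of the product / % |
|---|---|---|
| 0.333 | 17.4 | 32.8 |
| 0.833 | 16.9 | 35.3 |
| 2.00 | 16.2 | 36.6 |
| 4.00 | 16.2 | 33.9 |

(readings scatter by 1 percentage point)

* at 6.0 min, what has stopped the reaction, if anything has (forward and back rates have come level / all of the starting material has reacted / it is still moving)
* target at 6.0 min, in percent of the starting material charged
* isomer of the product at 6.0 min, in percent of the starting material charged

- charges are per starting volume, the dose included; the dosed solution carries all of it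
- the reaction counts as stopped when no species that holds the starting material changes by six tenths of a point or more over the second half of the time

- I fold the givens into one number, the usable share: one minus the ratio of the charges [protic impurity]/[starting material], which is 70.0% in this flask and 85.0% on Tuesday's run. I assume that the impurity is the limiting reagent of a quench, taking one equivalent of starting material, and that the rest behaves alike at either charge.
- I replace Tuesday's late curve by its mean over 2.00 min and 4.00 min, which gives 19.1% target and 41.5% isomer per usable share. That mean hides a fall of 2.7 percentage points in the isomer, so the isomer is my weaker number.
- As a test, Sunday's readings at 80.0 s give 19.9% and 43.6% per usable share, so one number serves the target well and the isomer less well.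
- Tuesday's target reads 16.2% and 16.2% at those times, both earlier than the asked time, and target plus isomer stall at 60.6% of the usable share. So I expect thermodynamic control, with this flask at 13.4% target and 29.1% isomer.
- The forecast says forward and back rates have come level, with target 13.4% (12.6% to 14.2%) and isomer 30% (27.5% to 32%), and the remainder, in its words, seems “held in a balance rather than consumed”. Its isomer stands 0.97 points above mine.
- The simulation of this flask gives forward and back rates have come level, with target 13.5% and isomer 29.4%.

    starting material ⇌ target (K = 1.20, k = 0.184 /s)
    starting material ⇌ isomer of the product (K = 2.60, k = 0.0667 /s)
    target ⇌ isomer of the product (k = 0.111 /s)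
    starting material + protic impurity → quenched substrate (k = 0.996 /M/s)
    starting material ⇌ dormant form (K = 1.40, k = 0.142 /s)

- This flask holds quenched substrate 30.0% at 6.00 min, against 30.0% reckoned from the usable share, and protic impurity 0% of its charge. The neighbouring flask takes 0.75 M of protic impurity, 0.750 equiv, with its other charges and time unchanged. Its usable share is 25.0%, so the same means give 4.78% target and 10.4% isomer. The simulated neighbour holds 4.84% target, 10.5% isomer and 75.0% quenched substrate at 6.00 min.

All runs were generated by integration from invented constants, noise included.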